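**Retrosynthetic overview**
1. 23 ⇒ penta-O-benzyl ether 22 ⇒ benzoic acid 17 + acetophenone 19. The pyranone ring C of the 7-methoxy half comes from esterification, Baker–Venkataraman shift and cyclodehydration, and the carboxyl carbon of 17 becomes C2.
2. Feature: ring B (C1'–C6') is a 1,3,4-trisubstituted phenol, with 4'-OH, C8'' of the apigenin half ortho to it on C3', and C2 para to it on C1'. This is a 3-aryl-4-hydroxybenzoate, the pattern produced by a 2-aryl-1-methoxy-3-silyloxybuta-1,3-diene and a propiolate. Ring B is therefore grown on C8'' (new bonds C5'–C6' and C1'–C2'), and the hindered C3'–C8'' bond is never made by joining two arenes.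
3. Diene 12 ⇒ 8''-acetonyl flavone 8 (one-carbon unit on the benzylic carbon = C2', then O-methylation and O-silylation) ⇒ 8''-allyl flavone 7 (Wacker oxidation). Allyl C1–C3 become C3', C4' and C5'.
4. The C3'–C8'' bond is set as an allyl–aryl bond by an aromatic Claisen rearrangement at the acetophenone stage (3 → 4), where only one ortho position is open. The phenol released is the only free one when the pyranone closes, so the allyl group can only end on C8''.
5. Ring order: pyranone of the apigenin half (step 5), ring B (step 10), pyranone of the 7-methoxy half (step 16).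

Key step: step 10

Assumption: the target has no stereocentre and its SMILES gives no descriptor for the C3'–C8'' axis, so the biaryl is built without control of axial configuration.

**Route**

Step 1
Reactants: 1 2',4',6'-trihydroxyacetophenone
Product: 2 1-[2,4-bis(benzyloxy)-6-hydroxyphenyl]ethanone
Conditions: BnBr (2.1 equiv), K2CO3, DMF, rt → 50 °C
Reagents that add atoms: benzyl bromide, BrCc1ccccc1
Why: Williamson etherification; with two equivalents of halide the para OH and one ortho OH are alkylated, while the last ortho OH stays hydrogen-bonded to the acetyl group and remains free.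

Step 2
Reactants: 2 1-[2,4-bis(benzyloxy)-6-hydroxyphenyl]ethanone
Product: 3 1-[2-(allyloxy)-4,6-bis(benzyloxy)phenyl]ethanone
Conditions: allyl bromide (1.5 equiv), K2CO3, DMF, 65 °C
Reagents that add atoms: allyl bromide, C=CCBr
Why: Williamson etherification; the chelated phenol should be alkylated once warmed with a reactive allylic halide in a dipolar aprotic solvent.

Step 3
Reactants: 3 1-[2-(allyloxy)-4,6-bis(benzyloxy)phenyl]ethanone
Product: 4 1-[3-allyl-4,6-bis(benzyloxy)-2-hydroxyphenyl]ethanone
Conditions: PhNEt2, 200 °C, Ar, sealed vessel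
Reagents that add atoms: none
Why: Aromatic Claisen rearrangement ([3,3] shift, then enolisation); one ortho position of the allyl ether carries the acetyl group, so the allyl group should be delivered to C3, and the basic solvent suppresses acid-induced closure of the o-allylphenol.

Step 4
Reactants: 4 1-[3-allyl-4,6-bis(benzyloxy)-2-hydroxyphenyl]ethanone; 5 4-(benzyloxy)benzoyl chloride
Product: 6 1-[3-allyl-4,6-bis(benzyloxy)-2-hydroxyphenyl]-3-[4-(benzyloxy)phenyl]propane-1,3-dione
Conditions: LiN(SiMe3)2 (3.3 equiv), THF, −78 → −10 °C; 5, −78 °C → rt; 1 M HCl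
Reagents that add atoms: none
Why: Crossed Claisen condensation of the lithium phenoxide–enolate dianion with the aroyl chloride (one-pot form of the Baker–Venkataraman sequence); any O-aroylated material is carried to the same diketone by the excess base, and the low temperature avoids allyl-to-propenyl isomerisation.

Step 5
Reactants: 6 1-[3-allyl-4,6-bis(benzyloxy)-2-hydroxyphenyl]-3-[4-(benzyloxy)phenyl]propane-1,3-dione
Product: 7 8-allyl-5,7-bis(benzyloxy)-2-[4-(benzyloxy)phenyl]chromen-4-one
Conditions: NaOAc, AcOH, reflux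
Reagents that add atoms: none
Why: Cyclodehydration of an o-hydroxyaryl 1,3-diketone (hemiketal formation, loss of water); the single free phenol lies between the acyl and allyl groups, so the allyl group must end on C8'', and buffered acetic acid spares the peri benzyl ether and the alkene.

Step 6
Reactants: 7 8-allyl-5,7-bis(benzyloxy)-2-[4-(benzyloxy)phenyl]chromen-4-one
Product: 8 5,7-bis(benzyloxy)-2-[4-(benzyloxy)phenyl]-8-(2-oxopropyl)chromen-4-one
Conditions: PdCl2 (10 mol%), CuCl (1 equiv), O2 (1 atm), DMF/H2O 7:1, rt → 40 °C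
Reagents that add atoms: water, O
Why: Tsuji–Wacker oxidation; divalent palladium activates the terminal alkene, water adds at the internal carbon, CuCl/O2 re-oxidises zerovalent palladium, and allylarenes give arylacetones in this way while the trisubstituted pyranone alkene is inert.

Step 7
Reactants: 8 5,7-bis(benzyloxy)-2-[4-(benzyloxy)phenyl]-8-(2-oxopropyl)chromen-4-one
Product: 10 5,7-bis(benzyloxy)-2-[4-(benzyloxy)phenyl]-8-[(Z)-1-hydroxy-3-oxobut-1-en-2-yl]chromen-4-one, via enaminone 9 (not isolated)
Conditions: Me2NCH(OMe)2 (2 equiv), PhMe, 105 °C; concentrate; 1 M HCl, THF, rt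
Reagents that add atoms: N,N-dimethylformamide dimethyl acetal, COC(OC)N(C)C; water, O
Why: Aminomethylenation with an amide acetal takes place at the more acidic benzylic CH2 of arylacetones, and mild acid hydrolysis of the vinylogous amide should give the chelated hydroxymethylene ketone (enol of the 3-oxo-2-arylbutanal).

Step 8
Reactants: 10 5,7-bis(benzyloxy)-2-[4-(benzyloxy)phenyl]-8-[(Z)-1-hydroxy-3-oxobut-1-en-2-yl]chromen-4-one
Product: 11 5,7-bis(benzyloxy)-2-[4-(benzyloxy)phenyl]-8-[(E)-1-methoxy-3-oxobut-1-en-2-yl]chromen-4-one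
Conditions: Me2SO4 (1.2 equiv), K2CO3, DMF, 0 °C → rt
Reagents that add atoms: dimethyl sulfate, COS(=O)(=O)OC
Why: O-Alkylation of a hydroxymethylene ketone enolate with a hard electrophile in a dipolar aprotic solvent occurs at the less hindered formyl oxygen and should favour the E enol ether (methoxy trans to acetyl), as in the preparation of (E)-2-aryl-3-methoxyacrylates.

Step 9
Reactants: 11 5,7-bis(benzyloxy)-2-[4-(benzyloxy)phenyl]-8-[(E)-1-methoxy-3-oxobut-1-en-2-yl]chromen-4-one
Product: 12 5,7-bis(benzyloxy)-2-[4-(benzyloxy)phenyl]-8-[(E)-1-methoxy-3-(trimethylsilyloxy)buta-1,3-dien-2-yl]chromen-4-one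
Conditions: Me3SiOTf (1.3 equiv), Et3N (2.5 equiv), Et2O/CH2Cl2, 0 °C; non-aqueous work-up, used crude
Reagents that add atoms: trimethylsilyl trifluoromethanesulfonate, C[Si](C)(C)OS(=O)(=O)C(F)(F)F
Why: Soft enolisation and O-silylation of a β-methoxy enone is the standard entry to 1-methoxy-3-silyloxydienes; the methyl group is the only enolisable position and the enol ether geometry is not touched.

Step 10
Reactants: 12 5,7-bis(benzyloxy)-2-[4-(benzyloxy)phenyl]-8-[(E)-1-methoxy-3-(trimethylsilyloxy)buta-1,3-dien-2-yl]chromen-4-one; 13 methyl propiolate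
Product: 15 methyl 3-{5,7-bis(benzyloxy)-2-[4-(benzyloxy)phenyl]-4-oxochromen-8-yl}-4-hydroxybenzoate, via cyclohexa-1,4-diene cycloadduct 14 (not isolated)
Conditions: 13 (5 equiv), PhMe, 115 °C, sealed tube; concentrate; 1 M HCl, THF, rt
Reagents that add atoms: none
Why: The methoxy and silyloxy donors raise the HOMO of 12 and place its largest coefficient on the terminal CH2 (future C5'), so diene and electron-poor alkyne should combine in a concerted, asynchronous, normal-electron-demand Diels–Alder reaction in which the C5'–C6' bond (diene CH2 to the β-carbon of 13) runs ahead of the C1'–C2' bond. The closest known reaction type is the benzannulation of 1-methoxy-3-silyloxybuta-1,3-dienes, 2-substituted ones included, with acetylenic esters to 4-hydroxybenzoates; only the flavone as 2-substituent is new. Ring B is closed in an intermolecular (4+2) mode, C2'–C5' coming from the diene and C1' and C6' from the alkyne, which gives the cyclohexa-1,4-diene 14. Acid then ionises the doubly allylic methoxy group, the silyl group leaves the resulting oxocarbenium ion and the dienone tautomerises to the phenol, so the one stereocentre of 14 (C2', racemic) is erased and none remains to be controlled. The selectivity needed is regiochemical (ester para and flavone ortho to the oxygen-bearing carbon) and is secured by the matched polarisation of the two partners, while reactivity rests on the E enol ether, which leaves only hydrogen atoms on the inward positions of the s-cis conformer. All phenols are benzylated, so nothing can add to the propiolate in a conjugate sense, and the trisubstituted, donor-stabilised pyranone C2''=C3'' bond should not compete as a dienophile.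

Step 11
Reactants: 15 methyl 3-{5,7-bis(benzyloxy)-2-[4-(benzyloxy)phenyl]-4-oxochromen-8-yl}-4-hydroxybenzoate
Product: 16 methyl 4-(benzyloxy)-3-{5,7-bis(benzyloxy)-2-[4-(benzyloxy)phenyl]-4-oxochromen-8-yl}benzoate
Conditions: BnBr (1.3 equiv), K2CO3, DMF, 50 °C
Reagents that add atoms: benzyl bromide, BrCc1ccccc1
Why: Williamson etherification; the para ester makes the phenol acidic enough for smooth alkylation despite the ortho aryl group.

Step 12
Reactants: 16 methyl 4-(benzyloxy)-3-{5,7-bis(benzyloxy)-2-[4-(benzyloxy)phenyl]-4-oxochromen-8-yl}benzoate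
Product: 17 4-(benzyloxy)-3-{5,7-bis(benzyloxy)-2-[4-(benzyloxy)phenyl]-4-oxochromen-8-yl}benzoic acid
Conditions: LiOH (5 equiv), THF/MeOH/H2O, 40 °C; 1 M HCl to pH 3
Reagents that add atoms: lithium hydroxide, [Li+].[OH-]
Why: Saponification of an unhindered methyl benzoate; even a reversible opening of the pyranone could only re-close to the same flavone on acidification, because the 5''-oxygen is benzylated.

Step 13
Reactants: 18 2',6'-dihydroxy-4'-methoxyacetophenone
Product: 19 1-[2-(benzyloxy)-6-hydroxy-4-methoxyphenyl]ethanone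
Conditions: BnBr (1.05 equiv), K2CO3 (1.1 equiv), acetone, reflux
Reagents that add atoms: benzyl bromide, BrCc1ccccc1
Why: Williamson mono-etherification; the two OH groups are equivalent, and after the first alkylation the remaining OH is firmly chelated to the ketone, so one equivalent of halide should stop at the mono-ether.

Step 14
Reactants: 17 4-(benzyloxy)-3-{5,7-bis(benzyloxy)-2-[4-(benzyloxy)phenyl]-4-oxochromen-8-yl}benzoic acid; 19 1-[2-(benzyloxy)-6-hydroxy-4-methoxyphenyl]ethanone
Product: 20 2-acetyl-3-(benzyloxy)-5-methoxyphenyl 4-(benzyloxy)-3-{5,7-bis(benzyloxy)-2-[4-(benzyloxy)phenyl]-4-oxochromen-8-yl}benzoate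
Conditions: DCC (1.2 equiv), DMAP (20 mol%), CH2Cl2, rt
Reagents that add atoms: none
Why: Steglich esterification; the acylpyridinium species acylates chelated o-hydroxyacetophenones, and the neutral conditions avoid exposing the pyranone carbonyl to chlorinating agents.

Step 15
Reactants: 20 2-acetyl-3-(benzyloxy)-5-methoxyphenyl 4-(benzyloxy)-3-{5,7-bis(benzyloxy)-2-[4-(benzyloxy)phenyl]-4-oxochromen-8-yl}benzoate
Product: 21 1-[2-(benzyloxy)-6-hydroxy-4-methoxyphenyl]-3-(4-(benzyloxy)-3-{5,7-bis(benzyloxy)-2-[4-(benzyloxy)phenyl]-4-oxochromen-8-yl}phenyl)propane-1,3-dione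
Conditions: KOt-Bu (2.5 equiv), THF, 0 °C → rt; 1 M HCl
Reagents that add atoms: none
Why: Baker–Venkataraman rearrangement; the methyl ketone enolate attacks the neighbouring aryl ester intramolecularly, formation of the diketonate–phenoxide drives the O-to-C acyl shift, and the bulky base does not add to the existing flavone.

Step 16
Reactants: 21 1-[2-(benzyloxy)-6-hydroxy-4-methoxyphenyl]-3-(4-(benzyloxy)-3-{5,7-bis(benzyloxy)-2-[4-(benzyloxy)phenyl]-4-oxochromen-8-yl}phenyl)propane-1,3-dione
Product: 22 penta-O-benzylsequoiaflavone (5,4',5'',7'',4'''-penta-O-benzyl-7-O-methyl-3',8''-biapigenin)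
Conditions: NaOAc, AcOH, reflux
Reagents that add atoms: none
Why: Cyclodehydration of the o-hydroxyaryl 1,3-diketone as in step 5; the free phenol closes onto the aroyl carbonyl, giving the 5-benzyloxy-7-methoxychromen-4-one.

Step 17
Reactants: 22 penta-O-benzylsequoiaflavone
Product: 23 sequoiaflavone
Conditions: H2 (1 atm), Pd/C (10 wt% Pd), THF/MeOH 1:1, rt
Reagents that add atoms: none
Why: Catalytic hydrogenolysis of the five aryl benzyl ethers; the aryl methyl ether is inert, and at one atmosphere and room temperature the conjugated pyranone double bonds should remain.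

**Compound list**
1 | 2',4',6'-trihydroxyacetophenone | CC(=O)c1c(O)cc(O)cc1O | starting material
2 | 1-[2,4-bis(benzyloxy)-6-hydroxyphenyl]ethanone | CC(=O)c1c(O)cc(OCc2ccccc2)cc1OCc1ccccc1 | intermediate
3 | 1-[2-(allyloxy)-4,6-bis(benzyloxy)phenyl]ethanone | CC(=O)c1c(OCC=C)cc(OCc2ccccc2)cc1OCc1ccccc1 | intermediate
4 | 1-[3-allyl-4,6-bis(benzyloxy)-2-hydroxyphenyl]ethanone | CC(=O)c1c(O)c(CC=C)c(OCc2ccccc2)cc1OCc1ccccc1 | intermediate
5 | 4-(benzyloxy)benzoyl chloride | O=C(Cl)c1ccc(OCc2ccccc2)cc1 | starting material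
6 | 1-[3-allyl-4,6-bis(benzyloxy)-2-hydroxyphenyl]-3-[4-(benzyloxy)phenyl]propane-1,3-dione | O=C(CC(=O)c1ccc(OCc2ccccc2)cc1)c1c(O)c(CC=C)c(OCc2ccccc2)cc1OCc1ccccc1 | intermediate
7 | 8-allyl-5,7-bis(benzyloxy)-2-[4-(benzyloxy)phenyl]chromen-4-one | C=CCc1c(OCc2ccccc2)cc(OCc2ccccc2)c2c(=O)cc(-c3ccc(OCc4ccccc4)cc3)oc12 | intermediate
8 | 5,7-bis(benzyloxy)-2-[4-(benzyloxy)phenyl]-8-(2-oxopropyl)chromen-4-one | CC(=O)Cc1c(OCc2ccccc2)cc(OCc2ccccc2)c2c(=O)cc(-c3ccc(OCc4ccccc4)cc3)oc12 | intermediate
9 | 5,7-bis(benzyloxy)-2-[4-(benzyloxy)phenyl]-8-[(E)-1-(dimethylamino)-3-oxobut-1-en-2-yl]chromen-4-one | CN(C)/C=C(\c1c(OCc2ccccc2)cc(OCc2ccccc2)c2c(=O)cc(-c3ccc(OCc4ccccc4)cc3)oc12)C(C)=O | intermediate (not isolated)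
10 | 5,7-bis(benzyloxy)-2-[4-(benzyloxy)phenyl]-8-[(Z)-1-hydroxy-3-oxobut-1-en-2-yl]chromen-4-one (chelated enol, in tautomeric equilibrium with the keto aldehyde) | O/C=C(/c1c(OCc2ccccc2)cc(OCc2ccccc2)c2c(=O)cc(-c3ccc(OCc4ccccc4)cc3)oc12)C(C)=O | intermediate
11 | 5,7-bis(benzyloxy)-2-[4-(benzyloxy)phenyl]-8-[(E)-1-methoxy-3-oxobut-1-en-2-yl]chromen-4-one | CO/C=C(\c1c(OCc2ccccc2)cc(OCc2ccccc2)c2c(=O)cc(-c3ccc(OCc4ccccc4)cc3)oc12)C(C)=O | intermediate
12 | 5,7-bis(benzyloxy)-2-[4-(benzyloxy)phenyl]-8-[(E)-1-methoxy-3-(trimethylsilyloxy)buta-1,3-dien-2-yl]chromen-4-one | CO/C=C(\c1c(OCc2ccccc2)cc(OCc2ccccc2)c2c(=O)cc(-c3ccc(OCc4ccccc4)cc3)oc12)C(=C)O[Si](C)(C)C | intermediate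
13 | methyl propiolate | C#CC(=O)OC | starting material
14 | methyl 5-{5,7-bis(benzyloxy)-2-[4-(benzyloxy)phenyl]-4-oxochromen-8-yl}-6-methoxy-4-(trimethylsilyloxy)cyclohexa-1,4-diene-1-carboxylate (racemic at C6) | COC(=O)C1=CCC(O[Si](C)(C)C)=C(c2c(OCc3ccccc3)cc(OCc3ccccc3)c3c(=O)cc(-c4ccc(OCc5ccccc5)cc4)oc23)C1OC | intermediate (not isolated)
15 | methyl 3-{5,7-bis(benzyloxy)-2-[4-(benzyloxy)phenyl]-4-oxochromen-8-yl}-4-hydroxybenzoate | COC(=O)c1ccc(O)c(-c2c(OCc3ccccc3)cc(OCc3ccccc3)c3c(=O)cc(-c4ccc(OCc5ccccc5)cc4)oc23)c1 | intermediate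
16 | methyl 4-(benzyloxy)-3-{5,7-bis(benzyloxy)-2-[4-(benzyloxy)phenyl]-4-oxochromen-8-yl}benzoate | COC(=O)c1ccc(OCc2ccccc2)c(-c2c(OCc3ccccc3)cc(OCc3ccccc3)c3c(=O)cc(-c4ccc(OCc5ccccc5)cc4)oc23)c1 | intermediate
17 | 4-(benzyloxy)-3-{5,7-bis(benzyloxy)-2-[4-(benzyloxy)phenyl]-4-oxochromen-8-yl}benzoic acid | OC(=O)c1ccc(OCc2ccccc2)c(-c2c(OCc3ccccc3)cc(OCc3ccccc3)c3c(=O)cc(-c4ccc(OCc5ccccc5)cc4)oc23)c1 | intermediate
18 | 2',6'-dihydroxy-4'-methoxyacetophenone | CC(=O)c1c(O)cc(OC)cc1O | starting material
19 | 1-[2-(benzyloxy)-6-hydroxy-4-methoxyphenyl]ethanone | CC(=O)c1c(O)cc(OC)cc1OCc1ccccc1 | intermediate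
20 | 2-acetyl-3-(benzyloxy)-5-methoxyphenyl 4-(benzyloxy)-3-{5,7-bis(benzyloxy)-2-[4-(benzyloxy)phenyl]-4-oxochromen-8-yl}benzoate | CC(=O)c1c(OCc2ccccc2)cc(OC)cc1OC(=O)c1ccc(OCc2ccccc2)c(-c2c(OCc3ccccc3)cc(OCc3ccccc3)c3c(=O)cc(-c4ccc(OCc5ccccc5)cc4)oc23)c1 | intermediate
21 | 1-[2-(benzyloxy)-6-hydroxy-4-methoxyphenyl]-3-(4-(benzyloxy)-3-{5,7-bis(benzyloxy)-2-[4-(benzyloxy)phenyl]-4-oxochromen-8-yl}phenyl)propane-1,3-dione | COc1cc(O)c(C(=O)CC(=O)c2ccc(OCc3ccccc3)c(-c3c(OCc4ccccc4)cc(OCc4ccccc4)c4c(=O)cc(-c5ccc(OCc6ccccc6)cc5)oc34)c2)c(OCc2ccccc2)c1 | intermediate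
22 | penta-O-benzylsequoiaflavone | COc1cc(OCc2ccccc2)c2c(=O)cc(-c3ccc(OCc4ccccc4)c(-c4c(OCc5ccccc5)cc(OCc5ccccc5)c5c(=O)cc(-c6ccc(OCc7ccccc7)cc6)oc45)c3)oc2c1 | intermediate
23 | sequoiaflavone | COc1cc(O)c2c(=O)cc(-c3ccc(O)c(-c4c(O)cc(O)c5c(=O)cc(-c6ccc(O)cc6)oc45)c3)oc2c1 | target

**Step count and risks**
Total: 17 steps. Longest linear sequence: 16 steps (steps 1–12 and 14–17, from 1); step 13 is a one-step branch.

Step 10 is the riskiest.
- The doubly ortho-substituted flavone on C3' stands orthogonal to the diene and crowds both of its faces. Cycloaddition may then become so slow that protodesilylation of the diene and thermal oligomerisation of the propiolate overtake it.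
- The fallback changes the class of diene and the leaving group. It sets out from enaminone 9, which is isolated after the first half of step 7 instead of being hydrolysed.
- Deprotonation of the methyl ketone with KN(SiMe3)2 in THF at −78 °C and trapping with t-BuMe2SiCl should give the 1-dimethylamino-3-(tert-butyldimethylsilyloxy)diene F1.
- 1-Amino-3-silyloxydienes are far more reactive than their methoxy counterparts, and the bulkier silyl group tolerates handling. F1 should add 13 at or slightly above room temperature with the same regiochemistry to give the aminocyclohexadiene adduct F2.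
- Aqueous HF in MeCN then expels dimethylamine and removes the silyl group, and the route is rejoined at 15.
- The methoxy diene remains the first choice because it is not basic and cannot enter the enamine-type stepwise additions that propiolates undergo.

Step 7 comes second.
- Condensation may drift from the crowded benzylic CH2 to the methyl group, occur twice, or stall.
- The fallback fixes the regiochemistry in a separate step and uses a small cationic one-carbon electrophile. It sets out from 8.
- Soft enolisation with Me3SiOTf/Et3N in CH2Cl2 removes the more acidic benzylic proton and should give the conjugated silyl enol ether F3 (mainly Z; its geometry has no consequence).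
- A Mukaiyama-type reaction with HC(OMe)3 and catalytic Me3SiOTf at −78 °C should give the β-keto dimethyl acetal F4 (racemic).
- DBU in warm toluene eliminates methanol under equilibrating conditions to the E enol ether, and the route is rejoined at 11, bypassing 9 and 10.

Step 17 comes third.
- Partly deprotected, poorly soluble biflavones may deposit on the catalyst, so that the hindered benzyl ethers are cleaved incompletely. Prolonged exposure may then begin to saturate the pyranone double bonds.
- The fallback replaces reduction by Lewis-acid cleavage. It sets out from 22 and uses BCl3 with pentamethylbenzene as cation scavenger in CH2Cl2 at −78 °C, followed by a methanol quench.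
- It returns directly at 23. The 7-methoxy group is not chelated to a carbonyl group and should survive. This fallback makes no new compound (F0).

**Further compounds**
F1 | step 10 | 5,7-bis(benzyloxy)-2-[4-(benzyloxy)phenyl]-8-[(E)-3-(tert-butyldimethylsilyloxy)-1-(dimethylamino)buta-1,3-dien-2-yl]chromen-4-one | CN(C)/C=C(\c1c(OCc2ccccc2)cc(OCc2ccccc2)c2c(=O)cc(-c3ccc(OCc4ccccc4)cc3)oc12)C(=C)O[Si](C)(C)C(C)(C)C
F2 | step 10 | methyl 5-{5,7-bis(benzyloxy)-2-[4-(benzyloxy)phenyl]-4-oxochromen-8-yl}-4-(tert-butyldimethylsilyloxy)-6-(dimethylamino)cyclohexa-1,4-diene-1-carboxylate (racemic) | COC(=O)C1=CCC(O[Si](C)(C)C(C)(C)C)=C(c2c(OCc3ccccc3)cc(OCc3ccccc3)c3c(=O)cc(-c4ccc(OCc5ccccc5)cc4)oc23)C1N(C)C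
F3 | step 7 | 5,7-bis(benzyloxy)-2-[4-(benzyloxy)phenyl]-8-[(Z)-2-(trimethylsilyloxy)prop-1-en-1-yl]chromen-4-one | C/C(O[Si](C)(C)C)=C/c1c(OCc2ccccc2)cc(OCc2ccccc2)c2c(=O)cc(-c3ccc(OCc4ccccc4)cc3)oc12
F4 | step 7 | 5,7-bis(benzyloxy)-2-[4-(benzyloxy)phenyl]-8-(1,1-dimethoxy-3-oxobutan-2-yl)chromen-4-one (racemic) | COC(OC)C(C(C)=O)c1c(OCc2ccccc2)cc(OCc2ccccc2)c2c(=O)cc(-c3ccc(OCc4ccccc4)cc3)oc12
F0 | step 17 | none | none
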